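**Retrosynthetic overview**
- The last bond made is C6(flavanone)–C3(pyranone). Unprotected (2S)-8-prenylpinocembrin is joined in the final step to the phenyliodonium ylide of the pyranone, which makes the natively nucleophilic pyranone C3 an electrophilic (enolonium-type) carbon.
- (2S)-8-Prenylpinocembrin comes from (2S)-pinocembrin: the prenyl group is put on O5 and moved to C8 by a Claisen–Cope cascade. The C2 stereocentre is bought and never opened.
- The ylide comes from 6-ethyl-4-hydroxy-5-methyl-2-pyranone, which comes from malonyl dichloride and the silyl enol ether of pentan-3-one.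
- Ring order: the pyranone ring is built first, in its own branch. Rings A, B and C of the flavanone are bought intact. No ring is formed after the coupling.

Assumption: (2S)-(−)-pinocembrin and the trimethylsilyl enol ether of pentan-3-one are bought as catalogue compounds (the latter is otherwise one step from pentan-3-one); the aryl–pyranone axis carries no stereodescriptor in the target and is not controlled.

**Step 1**
Reactants: 1 3-(trimethylsilyloxy)pent-2-ene (E/Z mixture); 2 malonyl dichloride
Product: 4 6-ethyl-4-hydroxy-5-methyl-2H-pyran-2-one, via 4-methyl-3,5-dioxoheptanoyl chloride 3 (not isolated)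
Conditions: Et2O, −78 °C to rt
Reagents that add atoms: none
Why: Pyranone annulation of a silyl enol ether with malonyl dichloride (Effenberger-type): C-acylation of the enol ether, then O-acylation of the ketone enol by the second acid chloride closes the lactone, which tautomerises to the 4-hydroxy-2-pyranone; no stereocentre is formed.

**Step 2**
Reactants: 4 6-ethyl-4-hydroxy-5-methyl-2H-pyran-2-one
Product: 5 6-ethyl-5-methyl-2-oxo-3-(phenyliodonio)-2H-pyran-4-olate (phenyliodonium ylide of 4)
Conditions: PhI(OAc)2, Na2CO3, H2O, 0 °C to rt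
Reagents that add atoms: (diacetoxyiodo)benzene, CC(=O)OI(OC(C)=O)c1ccccc1
Why: Iodonium ylide formation by condensation of the acidic C3–H (the only acidic carbon, pKa about 5) with the trivalent iodine reagent, the same reaction type that gives the stable ylides of 4-hydroxycoumarin and 4-hydroxy-6-methyl-2-pyranone.

**Step 3**
Reactants: 6 (2S)-pinocembrin [(2S)-5,7-dihydroxy-2-phenylchroman-4-one]
Product: 7 (2S)-7-acetoxy-5-hydroxy-2-phenylchroman-4-one
Conditions: Ac2O (1.1 equiv), pyridine, 0 °C to rt
Reagents that add atoms: acetic anhydride, CC(=O)OC(C)=O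
Why: Selective O-acylation of the free 7-OH, because the 5-OH is hydrogen-bonded to the 4-carbonyl and is much less reactive; C2 is untouched.

**Step 4**
Reactants: 7 (2S)-7-acetoxy-5-hydroxy-2-phenylchroman-4-one; 8 prenol (3-methylbut-2-en-1-ol)
Product: 9 (2S)-7-acetoxy-5-(3-methylbut-2-enyloxy)-2-phenylchroman-4-one
Conditions: PPh3, DIAD, THF, 0 °C to rt
Reagents that add atoms: none
Why: Mitsunobu etherification of the chelated 5-OH with a primary allylic alcohol (SN2 at CH2) under neutral conditions that cannot open the flavanone ring; C2 is untouched.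

**Step 5**
Reactants: 9 (2S)-7-acetoxy-5-(3-methylbut-2-enyloxy)-2-phenylchroman-4-one
Product: 12 (2S)-7-acetoxy-5-hydroxy-8-(3-methylbut-2-enyl)-2-phenylchroman-4-one, via Claisen dienone 10 (not isolated), via Cope dienone 11 (not isolated)
Conditions: Eu(fod)3 [tris(6,6,7,7,8,8,8-heptafluoro-2,2-dimethyloctane-3,5-dionato)europium] (10 mol%), CHCl3, 60 °C
Reagents that add atoms: none
Why: Claisen rearrangement to C6 (the only free ortho carbon of O5), Cope rearrangement on to C8 (its para carbon) and enolisation (para-Claisen–Cope cascade), accelerated by chelation of trivalent europium to the 4-carbonyl/5-oxygen pair, deliver an un-inverted prenyl group at C8; C2 is not involved and the sp3 ring carbons of 10 and 11 are transient.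

**Step 6**
Reactants: 12 (2S)-7-acetoxy-5-hydroxy-8-(3-methylbut-2-enyl)-2-phenylchroman-4-one
Product: 13 (2S)-5,7-dihydroxy-8-(3-methylbut-2-enyl)-2-phenylchroman-4-one [(2S)-8-prenylpinocembrin]
Conditions: K2CO3 (0.2 equiv), MeOH, 0 °C, 30 min; AcOH quench
Reagents that add atoms: none
Why: Transesterification of the aryl acetate to methanol, kept cold, brief and catalytic in base so that the retro-oxa-Michael ring opening that would racemise C2 does not compete.

**Step 7**
Reactants: 13 (2S)-8-prenylpinocembrin; 5 phenyliodonium ylide of the pyranone (1.3 equiv)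
Product: 14 (2S)-6-(6-ethyl-4-hydroxy-5-methyl-2-oxo-2H-pyran-3-yl)-5,7-dihydroxy-8-(3-methylbut-2-enyl)-2-phenylchroman-4-one (target)
Conditions: BF3·OEt2 (30 mol%), CH2Cl2, −40 °C to 0 °C, dark
Reagents that add atoms: none
Why: Proposed new method: BF3 binds the enolate oxygen of 5 and turns the ylide into an alkenyl(phenyl)iodonium species, an enolonium equivalent electrophilic at C3; C6 of 13, the only free position of ring A and activated by two ortho hydroxyls, attacks C3 in a Friedel–Crafts sense, iodobenzene leaves, and re-aromatisation with proton transfer to the pyranone oxygen gives 14 with no net acid consumed; the arene should outcompete the trisubstituted prenyl alkene as nucleophile, and the low temperature and sub-stoichiometric Lewis acid are chosen to keep the 7-OH/8-prenyl pair from closing to a chroman and to leave C2 untouched; the closest known reaction type is the BF3-mediated C-arylation of phenyliodonium ylides of cyclic 1,3-dicarbonyl compounds (2-hydroxy-1,4-naphthoquinone) with activated arenes, together with the use of 4-hydroxycoumarin iodonium ylides as C3 electrophiles.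

**Compound list**
1 | 3-(trimethylsilyloxy)pent-2-ene (E/Z mixture) | CC=C(CC)O[Si](C)(C)C | starting material
2 | malonyl dichloride | O=C(Cl)CC(=O)Cl | starting material
3 | 4-methyl-3,5-dioxoheptanoyl chloride (formed in the flask, step 1) | CCC(=O)C(C)C(=O)CC(=O)Cl | intermediate
4 | 6-ethyl-4-hydroxy-5-methyl-2H-pyran-2-one | CCc1oc(=O)cc(O)c1C | intermediate
5 | 6-ethyl-5-methyl-2-oxo-3-(phenyliodonio)-2H-pyran-4-olate | CCC1=C(C)C([O-])=C([I+]c2ccccc2)C(=O)O1 | intermediate
6 | (2S)-pinocembrin, (2S)-5,7-dihydroxy-2-phenylchroman-4-one | O=C1C[C@@H](c2ccccc2)Oc2cc(O)cc(O)c12 | starting material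
7 | (2S)-7-acetoxy-5-hydroxy-2-phenylchroman-4-one | O=C1C[C@@H](c2ccccc2)Oc2cc(OC(C)=O)cc(O)c12 | intermediate
8 | prenol, 3-methylbut-2-en-1-ol | CC(C)=CCO | starting material
9 | (2S)-7-acetoxy-5-(3-methylbut-2-enyloxy)-2-phenylchroman-4-one | O=C1C[C@@H](c2ccccc2)Oc2cc(OC(C)=O)cc(OCC=C(C)C)c12 | intermediate
10 | Claisen dienone, (2S)-7-acetoxy-6-(2-methylbut-3-en-2-yl)-2-phenyl-2,3-dihydro-4H-chromene-4,5(6H)-dione, C6 epimers (formed in the flask, step 5) | O=C1C[C@@H](c2ccccc2)OC2=C1C(=O)C(C(C)(C)C=C)C(OC(C)=O)=C2 | intermediate
11 | Cope dienone, (2S)-7-acetoxy-8-(3-methylbut-2-enyl)-2-phenyl-2,3-dihydro-4H-chromene-4,5(8H)-dione, C8 epimers (formed in the flask, step 5) | O=C1C[C@@H](c2ccccc2)OC2=C1C(=O)C=C(OC(C)=O)C2CC=C(C)C | intermediate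
12 | (2S)-7-acetoxy-5-hydroxy-8-(3-methylbut-2-enyl)-2-phenylchroman-4-one | O=C1C[C@@H](c2ccccc2)Oc2c(CC=C(C)C)c(OC(C)=O)cc(O)c12 | intermediate
13 | (2S)-5,7-dihydroxy-8-(3-methylbut-2-enyl)-2-phenylchroman-4-one, (2S)-8-prenylpinocembrin | O=C1C[C@@H](c2ccccc2)Oc2c(CC=C(C)C)c(O)cc(O)c12 | intermediate
14 | (2S)-6-(6-ethyl-4-hydroxy-5-methyl-2-oxo-2H-pyran-3-yl)-5,7-dihydroxy-8-(3-methylbut-2-enyl)-2-phenylchroman-4-one | CCc1oc(=O)c(-c2c(O)c(CC=C(C)C)c3c(c2O)C(=O)C[C@@H](c2ccccc2)O3)c(O)c1C | target

**Totals**
Total step count: 7. Longest linear sequence: 5 steps (6 → 7 → 9 → 12 → 13 → 14). The pyranone branch (1 + 2 → 4 → 5) is 2 steps and joins at step 7.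

**Three steps most likely to fail**

Step 7 (the coupling). The risks are attack of the activated ylide by the prenyl alkene or by a phenolic oxygen instead of C6, and acid-triggered chroman closure. The fallback sets out from 5 and 13 and comes back to the route at 14. Ylide 5 is oxidised with dimethyldioxirane (acetone, 0 °C) to the vicinal tricarbonyl compound 6-ethyl-5-methyl-2H-pyran-2,3,4(3H)-trione F1, whose central carbonyl carbon is now the electrophile. F1 and 13 in acetic acid at rt give, by a ninhydrin-type Friedel–Crafts hydroxyalkylation at C6, the tertiary carbinol (2S)-6-(6-ethyl-3-hydroxy-5-methyl-2,4-dioxo-3,4-dihydro-2H-pyran-3-yl)-5,7-dihydroxy-8-(3-methylbut-2-enyl)-2-phenylchroman-4-one F2 (carbinol epimers, possibly present as a cyclic hemiketal with a neighbouring phenol). Zn dust in acetic acid at rt then removes the hydroxyl that is alpha to both carbonyls and gives 14. This path uses no strong Lewis acid and no reagent that attacks alkenes.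

Step 5 (Claisen–Cope cascade). The risk is that the first dienone enolises to the 6-(1,1-dimethylallyl) phenol before the Cope step, or that the cascade stalls. The fallback sets out from 6 and comes back to the route at 13. Direct Friedel–Crafts C-prenylation of 6 with 2-methylbut-3-en-2-ol and BF3·OEt2 in dioxane at rt gives 13 together with its 6-prenyl isomer, which are separated by chromatography and assigned by HMBC. This replaces steps 3 to 6 at the cost of a regioisomer mixture and makes no new compound.

Step 1 (pyranone annulation). The risks are self-condensation of malonyl dichloride and O-acylation of the enol ether, giving a low yield. The fallback sets out from 1 and comes back to the route at 4. ZnCl2-catalysed (10 mol%) C-acylation of 1 with methyl 3-chloro-3-oxopropanoate in CH2Cl2 (0 °C to rt) gives the isolable methyl 4-methyl-3,5-dioxoheptanoate F3. DBU in refluxing toluene then closes F3 to 4 with loss of methanol.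

**Further compounds**
F1 | step 7 | 6-ethyl-5-methyl-2H-pyran-2,3,4(3H)-trione | CCC1=C(C)C(=O)C(=O)C(=O)O1
F2 | step 7 | (2S)-6-(6-ethyl-3-hydroxy-5-methyl-2,4-dioxo-3,4-dihydro-2H-pyran-3-yl)-5,7-dihydroxy-8-(3-methylbut-2-enyl)-2-phenylchroman-4-one (carbinol epimers) | CCC1=C(C)C(=O)C(O)(c2c(O)c(CC=C(C)C)c3c(c2O)C(=O)C[C@@H](c2ccccc2)O3)C(=O)O1
F0 | step 5 | none | none
F3 | step 1 | methyl 4-methyl-3,5-dioxoheptanoate | CCC(=O)C(C)C(=O)CC(=O)OC
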